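**Plan**

1. The retrosynthesis first cuts the two C–CH2 bonds of the methylene bridge (C8–CH2 on the chromene, CH2–C on triketone ring C). This gives a 5,7-dihydroxy-6-isobutyryl-2,2-dimethylchromene and a Mannich base of isobutyrylfilicinic acid.
2. It then cuts O1–C2 of pyran ring A back to an ortho-prenylphenol, and last cuts C4a–C8a and C5–C6 of benzene ring B into a cyclobutenone and a siloxyalkyne.
3. Enabling feature: ring B is hexasubstituted with oxygen on the alternate carbons C5, C7 and C8a, and each oxygen has a different origin. C8a–O comes from the ketene carbonyl (free OH), C5–O from the siloxyalkyne (OTIPS), C7–O from the 3-alkoxy group of the cyclobutenone. C6 takes the acyl precursor from cyclobutenone C2, C8–H comes from its CH2, and C4a carries the prenyl group of the alkyne.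
4. Forward: ring B by benzannulation (step 6), ring A by oxidative cyclisation onto the only free OH (step 7), carbinol to ketone, fluoride unmasking, then ring C (made separately from phloroglucinol) is attached through the methylene carbon (step 14).
5. Stereochemistry: the target is achiral. The single carbinol centre of the intermediates is formed racemic in step 2 and erased by oxidation in step 9.
6. Protecting groups: the C7 oxygen travels as a 2-(trimethylsilyl)ethyl ether and the carbinol as a TES ether, so the end game needs only fluoride and no Lewis acid near the chromene.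

Key step: step 6

Remark: ring A is the pyran, ring B the benzene ring (chromene numbering O1 to C8a) and ring C the triketone ring, drawn as the enol tautomer of the target. Ethyl 4-methylpent-3-enoate is taken as a purchasable ester, and every compound holding the carbinol centre is racemic.

**Route**

Step 1
Reactants: 1 2-(trimethylsilyl)ethanol; 2 trichloroethylene
Product: 5 (E)-[2-(1,2-dichloroethenyloxy)ethyl]trimethylsilane, via potassium alkoxide 3 (not isolated), via dichloroacetylene 4 (not isolated)
Conditions: KH, THF, 0 °C; then Cl2C=CHCl, −50 °C to rt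
Reagents that add atoms: none
Why: The alkoxide dehydrochlorinates trichloroethylene to dichloroacetylene and adds to it in an anti sense (elimination–addition vinylic substitution, the standard dichlorovinyl ether entry to ynol ethers), which should give the E ether; its geometry is lost in step 2.

Step 2
Reactants: 5 (E)-[2-(1,2-dichloroethenyloxy)ethyl]trimethylsilane; 6 isobutyraldehyde
Product: 10 triethyl({4-methyl-1-[2-(trimethylsilyl)ethoxy]pent-1-yn-3-yl}oxy)silane, via chloroalkynyl ether 7 (not isolated), via lithium alkoxyacetylide 8 (not isolated), via lithium propargylic alkoxide 9 (not isolated)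
Conditions: n-BuLi (2.1 equiv), THF, −78 to −40 °C; i-PrCHO, −78 °C; Et3SiCl, DMAP (cat.), −78 °C to rt; NaHCO3 work-up
Reagents that add atoms: triethylsilyl chloride, CC[Si](Cl)(CC)CC
Why: n-BuLi should take the dichlorovinyl ether through β-elimination and Cl/Li exchange to the lithium alkoxyacetylide, whose 1,2-addition to the aldehyde (acetylide addition) gives a racemic alkoxide that is silylated in the same flask, so the acid-labile alkoxypropargyl alcohol is never handled; the new stereocentre is formed without control and is erased in step 9.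

Step 3
Reactants: 10 triethyl({4-methyl-1-[2-(trimethylsilyl)ethoxy]pent-1-yn-3-yl}oxy)silane; 11 trichloroacetyl chloride
Product: 13 4,4-dichloro-2-[2-methyl-1-(triethylsilyloxy)propyl]-3-[2-(trimethylsilyl)ethoxy]cyclobut-2-en-1-one, via dichloroketene 12 (not isolated)
Conditions: Cl3CCOCl, zinc–copper couple, Et2O–DME, 0 °C to rt
Reagents that add atoms: none
Why: Ketene–alkyne [2+2] cycloaddition using dichloroketene made in the flask: the nucleophilic β-carbon of the ynol ether bonds to the ketene carbonyl carbon, which places the carbinol chain at C2 and the alkoxy group at C3, and DME ties up the ZnCl2 that could ionise the propargylic ether.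

Step 4
Reactants: 13 4,4-dichloro-2-[2-methyl-1-(triethylsilyloxy)propyl]-3-[2-(trimethylsilyl)ethoxy]cyclobut-2-en-1-one
Product: 14 2-[2-methyl-1-(triethylsilyloxy)propyl]-3-[2-(trimethylsilyl)ethoxy]cyclobut-2-en-1-one
Conditions: Zn dust, AcOH, TMEDA, EtOH, 0 °C to rt
Reagents that add atoms: none
Why: Reductive dechlorination of an α,α-dichloroketone by zinc under buffered protic conditions is the usual second stage of the dichloroketene route to cyclobutenones and should leave the vinylogous ester, the TES ether and the β-silylethyl group untouched.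

Step 5
Reactants: 15 ethyl 4-methylpent-3-enoate
Product: 19 triisopropyl[(5-methylhex-4-en-1-yn-1-yl)oxy]silane, via lithium dibromoenolate 16 (not isolated), via bromo lithio enolate 17 (not isolated), via lithium ynolate 18 (not isolated)
Conditions: CH2Br2, lithium 2,2,6,6-tetramethylpiperidide (from the amine and n-BuLi), THF, −78 °C; LiN(SiMe3)2; n-BuLi, −78 °C to rt; i-Pr3SiCl, −78 °C to rt
Reagents that add atoms: dibromomethane, BrCBr; triisopropylsilyl chloride, CC(C)[Si](Cl)(C(C)C)C(C)C
Why: Kowalski ester homologation: LiCHBr2 adds to the ester, Br/Li exchange on the dibromoenolate sets off a 1,2-shift of the alkyl group to give the ynolate, and the bulky chlorosilane silylates it on oxygen and not on carbon.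

Step 6
Reactants: 14 2-[2-methyl-1-(triethylsilyloxy)propyl]-3-[2-(trimethylsilyl)ethoxy]cyclobut-2-en-1-one; 19 triisopropyl[(5-methylhex-4-en-1-yn-1-yl)oxy]silane
Product: 24 2-(3-methylbut-2-enyl)-4-[2-methyl-1-(triethylsilyloxy)propyl]-3-(triisopropylsilyloxy)-5-[2-(trimethylsilyl)ethoxy]phenol, via vinylketene 20 (not isolated), via vinylcyclobutenone 21 (not isolated), via dienylketene 22 (not isolated), via cyclohexadienone 23 (not isolated)
Conditions: 19 (1.5 equiv), degassed PhMe, 80 °C then 110 °C, sealed tube
Reagents that add atoms: none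
Why: Heating opens cyclobutenone 14 by 4π electrocyclic cleavage of its C1–C4 bond to vinylketene 20, whose ketene C=C adds [2+2] to the siloxyalkyne to give 4-vinylcyclobutenone 21; a second 4π opening gives dienylketene 22, and 6π electrocyclisation followed by enolisation of cyclohexadienone 23 gives the phenol. This is the Danheiser benzannulation in its siloxyalkyne variant, run here on a 3-alkoxycyclobutenone so that the product is a phloroglucinol with three differentiated oxygens. Ring B is closed by the disrotatory 6π electrocyclisation of the dienylketene, after the two new skeletal bonds C4a–C8a and C5–C6 (chromene numbering) have been made in the ketene [2+2] event. No stereocentre is created; the carbinol centre is carried along racemic and 21 is only a transient mixture of diastereomers. The step needs one regiochemistry in the [2+2] event, and the polarisation of the partners secures it: the oxygen-free, nucleophilic alkyne carbon (the one bearing the prenyl group) bonds to the electrophilic ketene carbonyl carbon, so the ketene oxygen ends as the only free OH, ortho to the prenyl group and to the single ring CH, while OTIPS sits next to the carbinol chain. The small TES group on the carbinol and the excess of 19 are chosen to keep the crowded [2+2] event ahead of ketene dimerisation and of acylation of the product phenol by the ketene.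

Step 7
Reactants: 24 2-(3-methylbut-2-enyl)-4-[2-methyl-1-(triethylsilyloxy)propyl]-3-(triisopropylsilyloxy)-5-[2-(trimethylsilyl)ethoxy]phenol
Product: 26 triethyl(2-methyl-1-{2,2-dimethyl-5-(triisopropylsilyloxy)-7-[2-(trimethylsilyl)ethoxy]-2H-chromen-6-yl}propoxy)silane, via ortho-quinone methide 25 (not isolated)
Conditions: DDQ (1.1 equiv), PhH, rt to 60 °C
Reagents that add atoms: none
Why: DDQ dehydrogenation of an ortho-prenylphenol gives an ortho-quinone methide that closes by oxa-6π electrocyclisation to the 2,2-dimethyl-2H-chromene, and since the C5 oxygen is silylated the C8a hydroxyl is the only one that can close ring A.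

Step 8
Reactants: 26 triethyl(2-methyl-1-{2,2-dimethyl-5-(triisopropylsilyloxy)-7-[2-(trimethylsilyl)ethoxy]-2H-chromen-6-yl}propoxy)silane
Product: 27 1-{2,2-dimethyl-5-(triisopropylsilyloxy)-7-[2-(trimethylsilyl)ethoxy]-2H-chromen-6-yl}-2-methylpropan-1-ol
Conditions: HF·pyridine, pyridine, THF, 0 °C
Reagents that add atoms: none
Why: Selective desilylation by difference in silyl lability: buffered HF·pyridine should cleave the alkyl TES ether while the hindered aryl TIPS ether and the 2-(trimethylsilyl)ethyl ether stay, so the benzylic alcohol is freed while both ortho oxygens are still capped and no quinone methide can form from it.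

Step 9
Reactants: 27 1-{2,2-dimethyl-5-(triisopropylsilyloxy)-7-[2-(trimethylsilyl)ethoxy]-2H-chromen-6-yl}-2-methylpropan-1-ol
Product: 28 1-{2,2-dimethyl-5-(triisopropylsilyloxy)-7-[2-(trimethylsilyl)ethoxy]-2H-chromen-6-yl}-2-methylpropan-1-one
Conditions: Dess–Martin periodinane, NaHCO3, CH2Cl2, rt
Reagents that add atoms: none
Why: Dess–Martin oxidation converts hindered benzylic secondary alcohols to aryl ketones under neutral conditions that the chromene alkene and the silyl ethers tolerate, and it removes the only stereocentre.

Step 10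
Reactants: 28 1-{2,2-dimethyl-5-(triisopropylsilyloxy)-7-[2-(trimethylsilyl)ethoxy]-2H-chromen-6-yl}-2-methylpropan-1-one
Product: 29 1-(5,7-dihydroxy-2,2-dimethyl-2H-chromen-6-yl)-2-methylpropan-1-one
Conditions: Bu4NF (4 equiv), THF, rt to 50 °C; aq NH4Cl
Reagents that add atoms: none
Why: Fluoride-induced desilylation cleaves the aryl TIPS ether and fragments the 2-(trimethylsilyl)ethyl aryl ether by β-elimination to ethylene, Me3SiF and the phenoxide (a good leaving group next to the acyl group), which frees both phenols without a Lewis acid that could open the chromene.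

Step 11
Reactants: 30 phloroglucinol; 31 isobutyryl chloride
Product: 32 2-methyl-1-(2,4,6-trihydroxyphenyl)propan-1-one
Conditions: AlCl3, PhNO2, 65 °C; aq HCl
Reagents that add atoms: none
Why: Friedel–Crafts C-acylation of phloroglucinol by an acid chloride and AlCl3 is the standard route to acylphloroglucinols, and the first acyl group deactivates the ring against a second.

Step 12
Reactants: 32 2-methyl-1-(2,4,6-trihydroxyphenyl)propan-1-one
Product: 34 3,5-dihydroxy-4,4-dimethyl-2-(2-methylpropanoyl)cyclohexa-2,5-dien-1-one, via monomethyl acylphloroglucinol 33 (not isolated)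
Conditions: NaOMe (3 equiv), MeI (2.2 equiv), MeOH, 0 °C to rt
Reagents that add atoms: iodomethane, CI
Why: Base-mediated C-methylation of an acylphloroglucinol, dearomatising at the second methylation, is the classical entry to acylfilicinic acids; MeI is held near two equivalents to limit the trimethyl product.

Step 13
Reactants: 34 3,5-dihydroxy-4,4-dimethyl-2-(2-methylpropanoyl)cyclohexa-2,5-dien-1-one
Product: 35 6-[(dimethylamino)methyl]-3,5-dihydroxy-4,4-dimethyl-2-(2-methylpropanoyl)cyclohexa-2,5-dien-1-one
Conditions: Me2NCH2NMe2 (1.1 equiv), CH2Cl2, 0 °C to rt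
Reagents that add atoms: bis(dimethylamino)methane, CN(C)CN(C)C
Why: Mannich reaction: the acidic β-triketone protonates the aminal to the iminium ion, which its enolate captures at the only ring CH, and the betaine-like product should separate from the mixture.

Step 14
Reactants: 29 1-(5,7-dihydroxy-2,2-dimethyl-2H-chromen-6-yl)-2-methylpropan-1-one; 35 6-[(dimethylamino)methyl]-3,5-dihydroxy-4,4-dimethyl-2-(2-methylpropanoyl)cyclohexa-2,5-dien-1-one
Product: 37 6-{[5,7-dihydroxy-2,2-dimethyl-6-(2-methylpropanoyl)-2H-chromen-8-yl]methyl}-3,5-dihydroxy-4,4-dimethyl-2-(2-methylpropanoyl)cyclohexa-2,5-dien-1-one, via methylene trione 36 (not isolated)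
Conditions: 35 (1.2 equiv), dioxane, 70 °C, argon
Reagents that add atoms: none
Why: On warming, the Mannich base loses dimethylamine (retro-Michael) to the methylene trione, and the only free aromatic carbon of 29, C8, flanked by O1 and the C7 hydroxyl, adds to it in a Michael-type Friedel–Crafts alkylation; preforming the electrophile on ring C keeps formaldehyde away from 29 and so avoids the symmetrical dimers of a three-component condensation.

**Compound list**

1 | 2-(trimethylsilyl)ethanol | C[Si](C)(C)CCO | starting material
2 | trichloroethylene | ClC=C(Cl)Cl | starting material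
3 | potassium 2-(trimethylsilyl)ethoxide (formed in the flask) | C[Si](C)(C)CC[O-].[K+] | intermediate
4 | dichloroacetylene (formed in the flask) | ClC#CCl | intermediate
5 | (E)-[2-(1,2-dichloroethenyloxy)ethyl]trimethylsilane | C[Si](C)(C)CCO/C(Cl)=C\Cl | intermediate
6 | isobutyraldehyde | CC(C)C=O | starting material
7 | [2-(chloroethynyloxy)ethyl]trimethylsilane (formed in the flask) | C[Si](C)(C)CCOC#CCl | intermediate
8 | lithium [2-(trimethylsilyl)ethoxy]ethynide (formed in the flask) | C[Si](C)(C)CCOC#C[Li] | intermediate
9 | lithium 4-methyl-1-[2-(trimethylsilyl)ethoxy]pent-1-yn-3-olate, racemic (formed in the flask) | C[Si](C)(C)CCOC#CC(O[Li])C(C)C | intermediate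
10 | triethyl({4-methyl-1-[2-(trimethylsilyl)ethoxy]pent-1-yn-3-yl}oxy)silane, racemic | CC[Si](CC)(CC)OC(C#COCC[Si](C)(C)C)C(C)C | intermediate
11 | trichloroacetyl chloride | O=C(Cl)C(Cl)(Cl)Cl | starting material
12 | dichloroketene (formed in the flask) | O=C=C(Cl)Cl | intermediate
13 | 4,4-dichloro-2-[2-methyl-1-(triethylsilyloxy)propyl]-3-[2-(trimethylsilyl)ethoxy]cyclobut-2-en-1-one, racemic | O=C1C(C(O[Si](CC)(CC)CC)C(C)C)=C(OCC[Si](C)(C)C)C1(Cl)Cl | intermediate
14 | 2-[2-methyl-1-(triethylsilyloxy)propyl]-3-[2-(trimethylsilyl)ethoxy]cyclobut-2-en-1-one, racemic | O=C1CC(OCC[Si](C)(C)C)=C1C(O[Si](CC)(CC)CC)C(C)C | intermediate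
15 | ethyl 4-methylpent-3-enoate | CCOC(=O)CC=C(C)C | starting material
16 | lithium 1,1-dibromo-5-methylhexa-1,4-dien-2-olate (formed in the flask) | [Li]OC(CC=C(C)C)=C(Br)Br | intermediate
17 | lithium 1-bromo-1-lithio-5-methylhexa-1,4-dien-2-olate (formed in the flask) | [Li]OC(CC=C(C)C)=C([Li])Br | intermediate
18 | lithium 5-methylhex-4-en-1-yn-1-olate (formed in the flask) | [Li]OC#CCC=C(C)C | intermediate
19 | triisopropyl[(5-methylhex-4-en-1-yn-1-yl)oxy]silane | CC(C)=CCC#CO[Si](C(C)C)(C(C)C)C(C)C | intermediate
20 | 2-[2-methyl-1-(triethylsilyloxy)propyl]-3-[2-(trimethylsilyl)ethoxy]buta-1,3-dien-1-one, racemic (formed in the flask) | C=C(OCC[Si](C)(C)C)C(=C=O)C(O[Si](CC)(CC)CC)C(C)C | intermediate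
21 | 2-(3-methylbut-2-enyl)-4-[2-methyl-1-(triethylsilyloxy)propyl]-3-(triisopropylsilyloxy)-4-{1-[2-(trimethylsilyl)ethoxy]ethenyl}cyclobut-2-en-1-one, mixture of diastereomers (formed in the flask) | O=C1C(CC=C(C)C)=C(O[Si](C(C)C)(C(C)C)C(C)C)C1(C(OCC[Si](C)(C)C)=C)C(O[Si](CC)(CC)CC)C(C)C | intermediate
22 | dienylketene: 2-(3-methylbut-2-enyl)-4-[2-methyl-1-(triethylsilyloxy)propyl]-3-(triisopropylsilyloxy)-5-[2-(trimethylsilyl)ethoxy]hexa-1,3,5-trien-1-one, the isomer having the ketene and alkoxyvinyl groups cis on the central double bond (formed in the flask) | O=C=C(CC=C(C)C)/C(O[Si](C(C)C)(C(C)C)C(C)C)=C(\C(OCC[Si](C)(C)C)=C)C(O[Si](CC)(CC)CC)C(C)C | intermediate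
23 | 2-(3-methylbut-2-enyl)-4-[2-methyl-1-(triethylsilyloxy)propyl]-3-(triisopropylsilyloxy)-5-[2-(trimethylsilyl)ethoxy]cyclohexa-2,4-dien-1-one (formed in the flask) | O=C1CC(OCC[Si](C)(C)C)=C(C(O[Si](CC)(CC)CC)C(C)C)C(O[Si](C(C)C)(C(C)C)C(C)C)=C1CC=C(C)C | intermediate
24 | 2-(3-methylbut-2-enyl)-4-[2-methyl-1-(triethylsilyloxy)propyl]-3-(triisopropylsilyloxy)-5-[2-(trimethylsilyl)ethoxy]phenol, racemic | Oc1cc(OCC[Si](C)(C)C)c(C(O[Si](CC)(CC)CC)C(C)C)c(O[Si](C(C)C)(C(C)C)C(C)C)c1CC=C(C)C | intermediate
25 | ortho-quinone methide: 6-(3-methylbut-2-enylidene)-4-[2-methyl-1-(triethylsilyloxy)propyl]-5-(triisopropylsilyloxy)-3-[2-(trimethylsilyl)ethoxy]cyclohexa-2,4-dien-1-one, alkenyl group on the carbonyl side (formed in the flask) | O=C1C=C(OCC[Si](C)(C)C)C(C(O[Si](CC)(CC)CC)C(C)C)=C(O[Si](C(C)C)(C(C)C)C(C)C)/C1=C/C=C(C)C | intermediate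
26 | triethyl(2-methyl-1-{2,2-dimethyl-5-(triisopropylsilyloxy)-7-[2-(trimethylsilyl)ethoxy]-2H-chromen-6-yl}propoxy)silane, racemic | CC1(C)C=Cc2c(O1)cc(OCC[Si](C)(C)C)c(C(O[Si](CC)(CC)CC)C(C)C)c2O[Si](C(C)C)(C(C)C)C(C)C | intermediate
27 | 1-{2,2-dimethyl-5-(triisopropylsilyloxy)-7-[2-(trimethylsilyl)ethoxy]-2H-chromen-6-yl}-2-methylpropan-1-ol, racemic | CC1(C)C=Cc2c(O1)cc(OCC[Si](C)(C)C)c(C(O)C(C)C)c2O[Si](C(C)C)(C(C)C)C(C)C | intermediate
28 | 1-{2,2-dimethyl-5-(triisopropylsilyloxy)-7-[2-(trimethylsilyl)ethoxy]-2H-chromen-6-yl}-2-methylpropan-1-one | CC1(C)C=Cc2c(O1)cc(OCC[Si](C)(C)C)c(C(=O)C(C)C)c2O[Si](C(C)C)(C(C)C)C(C)C | intermediate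
29 | 1-(5,7-dihydroxy-2,2-dimethyl-2H-chromen-6-yl)-2-methylpropan-1-one | CC1(C)C=Cc2c(O1)cc(O)c(C(=O)C(C)C)c2O | intermediate
30 | phloroglucinol (benzene-1,3,5-triol) | Oc1cc(O)cc(O)c1 | starting material
31 | isobutyryl chloride | CC(C)C(=O)Cl | starting material
32 | 2-methyl-1-(2,4,6-trihydroxyphenyl)propan-1-one (phlorisobutyrophenone) | CC(C)C(=O)c1c(O)cc(O)cc1O | intermediate
33 | 2-methyl-1-(2,4,6-trihydroxy-3-methylphenyl)propan-1-one (formed in the flask) | CC(C)C(=O)c1c(O)cc(O)c(C)c1O | intermediate
34 | 3,5-dihydroxy-4,4-dimethyl-2-(2-methylpropanoyl)cyclohexa-2,5-dien-1-one (isobutyrylfilicinic acid) | CC(C)C(=O)C1=C(O)C(C)(C)C(O)=CC1=O | intermediate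
35 | 6-[(dimethylamino)methyl]-3,5-dihydroxy-4,4-dimethyl-2-(2-methylpropanoyl)cyclohexa-2,5-dien-1-one (drawn neutral, expected as the internal salt) | CC(C)C(=O)C1=C(O)C(C)(C)C(O)=C(CN(C)C)C1=O | intermediate
36 | 3-hydroxy-4,4-dimethyl-6-methylidene-2-(2-methylpropanoyl)cyclohex-2-ene-1,5-dione (formed in the flask) | CC(C)C(=O)C1=C(O)C(C)(C)C(=O)C(=C)C1=O | intermediate
37 | 6-{[5,7-dihydroxy-2,2-dimethyl-6-(2-methylpropanoyl)-2H-chromen-8-yl]methyl}-3,5-dihydroxy-4,4-dimethyl-2-(2-methylpropanoyl)cyclohexa-2,5-dien-1-one (CNP0318758.0) | CC(C)C(=O)C1=C(O)C(C)(C)C(O)=C(Cc2c(O)c(C(=O)C(C)C)c(O)c3c2OC(C)(C)C=C3)C1=O | target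

**Count**

Total steps: 14. Longest linear sequence: 10 steps (steps 1–4, 6–10 and 14, from 2-(trimethylsilyl)ethanol). Step 5 and steps 11–13 are side branches.

**Steps most likely to fail**

Step 6. The [2+2] addition of the bulky siloxyalkyne to the ketene carbon that carries the branched carbinol chain may be outrun by ketene dimerisation, by acylation of the product phenol, or by oxygen-to-carbon silyl migration in 19 at the temperature needed to open the 3-alkoxycyclobutenone. The fallback sets out from 32 and comes back at 29. Compound 32 would be heated with 3-methylbut-2-enal and ethylenediammonium diacetate in toluene (Knoevenagel condensation, then oxa-6π closure of the dienone). The non-chelated hydroxyl para to the acyl group should react preferentially, and the 8-acyl isomer would be removed by chromatography. No new compound lies on this path (F0), and step 14 follows unchanged.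

Step 3. ZnCl2 formed alongside the ketene may ionise the propargylic silyl ether or oligomerise the ynol ether, and chlorine may shift in the dichlorocyclobutenone before it is reduced. The fallback sets out from 10 and comes back at 14, so 13 and step 4 are bypassed. N,N-dimethylacetamide, Tf2O and 2,4,6-collidine in CH2Cl2 would generate the keteniminium ion in the presence of 10. Its [2+2] cycloaddition (same polarity as the ketene addition) would give the cyclobuteniminium salt, N,N-dimethyl-{2-[2-methyl-1-(triethylsilyloxy)propyl]-3-[2-(trimethylsilyl)ethoxy]cyclobut-2-en-1-ylidene}ammonium trifluoromethanesulfonate F1. Buffered hydrolysis (aq NaHCO3) at the iminium carbon would then give 14.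

Step 5. Deprotonation of the doubly activated CH2 of the β,γ-unsaturated ester by LiCHBr2 or the amide bases may compete with carbonyl addition and let the double bond move into conjugation. The fallback sets out from 15 and comes back at 18, then 19. i-Bu2AlH at −78 °C would reduce 15 to 4-methylpent-3-enal F2. Corey–Fuchs olefination (CBr4, PPh3) would give 1,1-dibromo-5-methylhexa-1,4-diene F3. Two equivalents of n-BuLi would convert it to lithium 5-methylhex-4-en-1-ynide F4. Oxidation of this acetylide by t-BuOOLi (from t-BuOOH and LiN(SiMe3)2) would give ynolate 18, which i-Pr3SiOTf would silylate on oxygen to 19.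

**Further compounds**

F0 | step 6 | none | none
F1 | step 3 | N,N-dimethyl-{2-[2-methyl-1-(triethylsilyloxy)propyl]-3-[2-(trimethylsilyl)ethoxy]cyclobut-2-en-1-ylidene}ammonium trifluoromethanesulfonate | C[N+](C)=C1CC(OCC[Si](C)(C)C)=C1C(O[Si](CC)(CC)CC)C(C)C.[O-]S(=O)(=O)C(F)(F)F
F2 | step 5 | 4-methylpent-3-enal | CC(C)=CCC=O
F3 | step 5 | 1,1-dibromo-5-methylhexa-1,4-diene | CC(C)=CCC=C(Br)Br
F4 | step 5 | lithium 5-methylhex-4-en-1-ynide | [Li]C#CCC=C(C)C
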